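**Plan**
Numbering: bicyclic core C1–C3, N4, C5–C9, C9a; C9 carries C10 (CH with the ethyl group) and lactone B (O–C11, C12, C13 with methyl, C14=O); C3 carries lactone A (O–C18, C19, C20 with methyl, C21=O).
Cuts, last to first: C3–C18 (vinylogous Mannich on a C3 lactam), C13–CH3, N4–C3 and N4–C9a (lactam and azepane from one azido keto ester), C9a–C1, C11–C12, and finally C9–C10.
Enabling feature: the ring oxygen of lactone B on C11 and N4 on C9a are 1,4-related across C10–C9, so C10 is the α-carbon of butanal and C9 the β-carbon of a nitroalkene with the nitro group on C9a. The nitro group is a helper (acceptor, then C9a nucleophile for C1) that is removed by a Nef reaction.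
Forward: C9–C10 union, lactone B ring, C9a–C1 chain, azepane then pyrrolidinone ring in one operation, C13 methyl (before lactone A exists), lactone A ring.
Stereochemistry: C9 and C10 from the aminocatalyst (the only external chirality); C11 by Felkin addition; C9a by hydride delivery anti to the C9 substituent; C13 by alkylation anti to C11; C3 by attack anti to C9; C18 by the threo preference of the Mannich step; C20 by hydrogenation anti to C18.

Key step: step 3

Remark: 12 and 13 are carried as mixtures of C9a epimers, which is of no consequence because C9a is trigonal in 15 and 17.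

Step 1
Reactants: 1 5-chloropentanal; 2 nitromethane
Product: 3 6-chloro-1-nitrohexan-2-ol (racemic)
Conditions: MeNO2 (5 equiv), NaOH (10 mol %), MeOH, 0 °C
Reagents that add atoms: none
Why: Henry (nitroaldol) addition of the nitromethane anion to the unhindered aldehyde should be fast under catalytic hydroxide, and the new carbinol centre is irrelevant because it is eliminated in step 2.

Step 2
Reactants: 3 6-chloro-1-nitrohexan-2-ol
Product: 5 (E)-6-chloro-1-nitrohex-1-ene, via mesylate 4 (not isolated)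
Conditions: MsCl, Et3N, CH2Cl2, 0 °C
Reagents that add atoms: none
Why: Mesylation followed by E1cB elimination (nitroaldol dehydration) should give the conjugated nitroalkene, the (E)-isomer being the thermodynamic product.

Step 3
Reactants: 5 (E)-6-chloro-1-nitrohex-1-ene; 6 butanal
Product: 7 (2R,3R)-7-chloro-2-ethyl-3-(nitromethyl)heptanal
Conditions: (S)-2-[diphenyl(trimethylsilyloxy)methyl]pyrrolidine (10 mol %), 4-nitrophenol (10 mol %), toluene, 0 °C to rt
Reagents that add atoms: none
Why: The catalyst condenses with butanal to the (E)-enamine, C10 of which adds to C9 of the nitroalkene through an acyclic synclinal transition state, and hydrolysis of the iminium nitronate returns the catalyst and the γ-nitro aldehyde. The closest known reaction type is the Hayashi–Jørgensen diarylprolinol silyl ether Michael addition of linear aldehydes to aliphatic (E)-nitroalkenes. No ring is closed. C10 is controlled by the diphenyl(trimethylsilyloxy)methyl group, which blocks one face of the enamine, and C9 by the approach of the (E)-nitroalkene with its nitro group gauche to the enamine nitrogen, which should lead to the syn (2R,3R) adduct with the (S)-catalyst. The step needs enantio- and syn-selectivity, a single addition and no self-aldol of butanal; the nitro group on C9a makes C9 the most electrophilic carbon present, the (E)-geometry of 5 secures the syn relationship, and the primary chloride is inert to the hindered amine. This catalytic event is the only external source of chirality, the other six stereocentres being relayed from C9 and C10.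

Step 4
Reactants: 7 (2R,3R)-7-chloro-2-ethyl-3-(nitromethyl)heptanal; 8 (1-ethoxycyclopropoxy)trimethylsilane
Product: 10 (5R)-5-[(3R,4R)-8-chloro-4-(nitromethyl)octan-3-yl]oxolan-2-one, via hydroxy ester 9 (not isolated)
Conditions: 8, TiCl4, CH2Cl2, rt (gives Cl3TiCH2CH2CO2Et); 7, 0 °C; then TsOH (cat.), toluene, 60 °C
Reagents that add atoms: none
Why: Nakamura–Kuwajima titanium homoenolate addition followed by acid-catalysed lactonisation builds the γ-lactone, and C11 should be set by Felkin–Anh addition anti to the branched C9 substituent on the α-stereocentre C10, which places ethyl and oxygen syn (11R).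

Step 5
Reactants: 10 (5R)-5-[(3R,4R)-8-chloro-4-(nitromethyl)octan-3-yl]oxolan-2-one; 11 methyl acrylate
Product: 12 methyl (4RS,5R,6R)-5-(4-chlorobutyl)-4-nitro-6-[(2R)-5-oxooxolan-2-yl]octanoate
Conditions: DBU (0.3 equiv), MeCN, 0 °C to rt
Reagents that add atoms: none
Why: The nitro-Michael addition of the primary nitronate at C9a to the acrylate forms the C9a–C1 bond without touching C9, a second addition is disfavoured by the branching at C9, and the C9a configuration does not matter.

Step 6
Reactants: 12 methyl (4RS,5R,6R)-5-(4-chlorobutyl)-4-nitro-6-[(2R)-5-oxooxolan-2-yl]octanoate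
Product: 13 methyl (4RS,5R,6R)-5-(4-azidobutyl)-4-nitro-6-[(2R)-5-oxooxolan-2-yl]octanoate
Conditions: NaN3, NaI (cat.), DMF, 60 °C
Reagents that add atoms: sodium azide [Na+].[N-]=[N+]=[N-]
Why: Iodide-assisted SN2 displacement of the primary chloride by azide installs the future N4 under conditions too weakly basic to affect the stereocentres.

Step 7
Reactants: 13 methyl (4RS,5R,6R)-5-(4-azidobutyl)-4-nitro-6-[(2R)-5-oxooxolan-2-yl]octanoate
Product: 15 methyl (5R,6R)-5-(4-azidobutyl)-4-oxo-6-[(2R)-5-oxooxolan-2-yl]octanoate, via sodium nitronate 14 (not isolated)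
Conditions: NaOMe (1.0 equiv), MeOH, 0 °C; O3, −78 °C; Me2S
Reagents that add atoms: ozone [O-][O+]=O
Why: This is the Nef reaction in its ozonolytic (McMurry) form, in which the single equivalent of methoxide is consumed by the acidic nitro compound so that lactone and ester survive, ozone cleaves the nitronate C=N bond at low temperature to the C9a ketone, and the adjacent C9 centre should not be enolised.

Step 8
Reactants: 15 methyl (5R,6R)-5-(4-azidobutyl)-4-oxo-6-[(2R)-5-oxooxolan-2-yl]octanoate
Product: 19 (9R,9aS)-9-{(1R)-1-[(2R)-5-oxooxolan-2-yl]propyl}octahydro-3H-pyrrolo[1,2-a]azepin-3-one, via iminophosphorane 16 (not isolated), via cyclic imine 17 (not isolated), via amino ester 18 (not isolated)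
Conditions: PPh3, THF, rt to 60 °C; NaBH4, MeOH, −40 to 0 °C; toluene, 80 °C
Reagents that add atoms: none
Why: Staudinger reaction and intramolecular aza-Wittig condensation (precedented for Stemona azepanes) close the seven-membered ketimine, borohydride should attack C9a anti to the pseudoaxial C9 substituent (A1,2 strain) to give the cis 9,9a relationship (9aS), and the freed secondary amine closes the γ-lactam on the methyl ester.

Step 9
Reactants: 19 (9R,9aS)-9-{(1R)-1-[(2R)-5-oxooxolan-2-yl]propyl}octahydro-3H-pyrrolo[1,2-a]azepin-3-one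
Product: 21 (9R,9aS)-9-{(1R)-1-[(2R,4S)-4-methyl-5-oxooxolan-2-yl]propyl}octahydro-3H-pyrrolo[1,2-a]azepin-3-one, via lithium enolate 20 (not isolated)
Conditions: LiN(SiMe3)2 (1.05 equiv), THF, −78 °C; MeI
Reagents that add atoms: iodomethane CI
Why: In this lactone enolate alkylation the amide base should deprotonate the lactone in preference to the less acidic tertiary lactam (as in the classical stemoamide endgame) and iodomethane should enter anti to the C11 substituent, giving the trans (13S) methyl lactone.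

Step 10
Reactants: 22 3-methylfuran-2(5H)-one
Product: 23 triisopropyl[(3-methylfuran-2-yl)oxy]silane
Conditions: iPr3SiOTf, Et3N, CH2Cl2, 0 °C
Reagents that add atoms: triisopropylsilyl trifluoromethanesulfonate CC(C)[Si](C(C)C)(C(C)C)OS(=O)(=O)C(F)(F)F
Why: Soft enolisation and O-silylation of the butenolide gives the aromatic 2-silyloxyfuran that serves as the vinylogous nucleophile.

Step 11
Reactants: 21 (9R,9aS)-9-{(1R)-1-[(2R,4S)-4-methyl-5-oxooxolan-2-yl]propyl}octahydro-3H-pyrrolo[1,2-a]azepin-3-one; 23 triisopropyl[(3-methylfuran-2-yl)oxy]silane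
Product: 25 (5S)-3-methyl-5-[(3S,9R,9aS)-9-{(1R)-1-[(2R,4S)-4-methyl-5-oxooxolan-2-yl]propyl}octahydro-1H-pyrrolo[1,2-a]azepin-3-yl]furan-2(5H)-one, via N,O-silyl acetal 24 (not isolated)
Conditions: IrCl(CO)(PPh3)2 (1 mol %), (Me2HSi)2O, toluene, rt; then 23, Me3SiOTf (20 mol %), CH2Cl2, −78 to −20 °C
Reagents that add atoms: none
Why: Iridium-catalysed hydrosilylation should reduce the tertiary lactam in the presence of the lactone (as shown on stemoamide) to the N,O-silyl acetal, whose iminium ion undergoes a vinylogous Mannich reaction at C5 of the silyloxyfuran; attack on the face of C3 anti to the C9a–C9 bond should give the 3,9a-trans pyrrolidine (3S) and the usual threo preference should set 18S.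

Step 12
Reactants: 25 (5S)-3-methyl-5-[(3S,9R,9aS)-9-{(1R)-1-[(2R,4S)-4-methyl-5-oxooxolan-2-yl]propyl}octahydro-1H-pyrrolo[1,2-a]azepin-3-yl]furan-2(5H)-one
Product: 26 (3S,5S)-3-methyl-5-[(3S,9R,9aS)-9-{(1R)-1-[(2R,4S)-4-methyl-5-oxooxolan-2-yl]propyl}octahydro-1H-pyrrolo[1,2-a]azepin-3-yl]oxolan-2-one
Conditions: H2 (1 atm), Pd/C, EtOAc, rt
Reagents that add atoms: none
Why: Heterogeneous hydrogenation should deliver hydrogen to the butenolide face opposite the pyrrolidine substituent on C18, giving the cis (20S) methyl lactone as precedented for Stemona butenolides.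

**Compound list**
1 | 5-chloropentanal | O=CCCCCCl | starting material
2 | nitromethane | C[N+](=O)[O-] | starting material
3 | 6-chloro-1-nitrohexan-2-ol (racemic) | [O-][N+](=O)CC(O)CCCCCl | intermediate
4 | 6-chloro-1-nitrohexan-2-yl methanesulfonate | [O-][N+](=O)CC(OS(C)(=O)=O)CCCCCl | intermediate
5 | (E)-6-chloro-1-nitrohex-1-ene | [O-][N+](=O)/C=C/CCCCCl | intermediate
6 | butanal | CCCC=O | starting material
7 | (2R,3R)-7-chloro-2-ethyl-3-(nitromethyl)heptanal | CC[C@H]([C@H](C[N+](=O)[O-])CCCCCl)C=O | intermediate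
8 | (1-ethoxycyclopropoxy)trimethylsilane | CCOC1(O[Si](C)(C)C)CC1 | starting material
9 | ethyl (4R,5R,6R)-10-chloro-5-ethyl-4-hydroxy-6-(nitromethyl)decanoate | CC[C@H]([C@H](C[N+](=O)[O-])CCCCCl)[C@H](O)CCC(=O)OCC | intermediate
10 | (5R)-5-[(3R,4R)-8-chloro-4-(nitromethyl)octan-3-yl]oxolan-2-one | CC[C@H]([C@H](C[N+](=O)[O-])CCCCCl)[C@H]1CCC(=O)O1 | intermediate
11 | methyl acrylate | C=CC(=O)OC | starting material
12 | methyl (4RS,5R,6R)-5-(4-chlorobutyl)-4-nitro-6-[(2R)-5-oxooxolan-2-yl]octanoate | CC[C@H]([C@H](C(CCC(=O)OC)[N+](=O)[O-])CCCCCl)[C@H]1CCC(=O)O1 | intermediate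
13 | methyl (4RS,5R,6R)-5-(4-azidobutyl)-4-nitro-6-[(2R)-5-oxooxolan-2-yl]octanoate | CC[C@H]([C@H](C(CCC(=O)OC)[N+](=O)[O-])CCCCN=[N+]=[N-])[C@H]1CCC(=O)O1 | intermediate
14 | sodium nitronate of 13 | CC[C@H]([C@H](C(CCC(=O)OC)=[N+]([O-])[O-])CCCCN=[N+]=[N-])[C@H]1CCC(=O)O1.[Na+] | intermediate
15 | methyl (5R,6R)-5-(4-azidobutyl)-4-oxo-6-[(2R)-5-oxooxolan-2-yl]octanoate | CC[C@H]([C@H](C(=O)CCC(=O)OC)CCCCN=[N+]=[N-])[C@H]1CCC(=O)O1 | intermediate
16 | methyl (5R,6R)-4-oxo-6-[(2R)-5-oxooxolan-2-yl]-5-{4-[(triphenylphosphoranylidene)amino]butyl}octanoate | CC[C@H]([C@H](C(=O)CCC(=O)OC)CCCCN=P(c1ccccc1)(c1ccccc1)c1ccccc1)[C@H]1CCC(=O)O1 | intermediate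
17 | methyl 3-[(6R)-6-{(1R)-1-[(2R)-5-oxooxolan-2-yl]propyl}-3,4,5,6-tetrahydro-2H-azepin-7-yl]propanoate | CC[C@H]([C@H]1CCCCN=C1CCC(=O)OC)[C@H]1CCC(=O)O1 | intermediate
18 | methyl 3-[(2S,3R)-3-{(1R)-1-[(2R)-5-oxooxolan-2-yl]propyl}azepan-2-yl]propanoate | CC[C@H]([C@H]1CCCCN[C@H]1CCC(=O)OC)[C@H]1CCC(=O)O1 | intermediate
19 | (9R,9aS)-9-{(1R)-1-[(2R)-5-oxooxolan-2-yl]propyl}octahydro-3H-pyrrolo[1,2-a]azepin-3-one | CC[C@H]([C@H]1CCCCN2[C@H]1CCC2=O)[C@H]1CCC(=O)O1 | intermediate
20 | lithium enolate of lactone B of 19 | CC[C@H]([C@H]1CCCCN2[C@H]1CCC2=O)[C@H]1CC=C(O[Li])O1 | intermediate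
21 | (9R,9aS)-9-{(1R)-1-[(2R,4S)-4-methyl-5-oxooxolan-2-yl]propyl}octahydro-3H-pyrrolo[1,2-a]azepin-3-one | CC[C@H]([C@H]1CCCCN2[C@H]1CCC2=O)[C@H]1C[C@H](C)C(=O)O1 | intermediate
22 | 3-methylfuran-2(5H)-one | CC1=CCOC1=O | starting material
23 | triisopropyl[(3-methylfuran-2-yl)oxy]silane | CC1=C(O[Si](C(C)C)(C(C)C)C(C)C)OC=C1 | intermediate
24 | (3S,5R)-3-methyl-5-[(1R)-1-{(9R,9aS)-3-[(1,1,3,3-tetramethyldisiloxanyl)oxy]octahydro-1H-pyrrolo[1,2-a]azepin-9-yl}propyl]oxolan-2-one (C3 epimers) | CC[C@H]([C@H]1CCCCN2[C@H]1CCC2O[Si](C)(C)O[SiH](C)C)[C@H]1C[C@H](C)C(=O)O1 | intermediate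
25 | (5S)-3-methyl-5-[(3S,9R,9aS)-9-{(1R)-1-[(2R,4S)-4-methyl-5-oxooxolan-2-yl]propyl}octahydro-1H-pyrrolo[1,2-a]azepin-3-yl]furan-2(5H)-one | CC[C@H]([C@H]1CCCCN2[C@H]1CC[C@H]2[C@@H]1C=C(C)C(=O)O1)[C@H]1C[C@H](C)C(=O)O1 | intermediate
26 | (3S,5S)-3-methyl-5-[(3S,9R,9aS)-9-{(1R)-1-[(2R,4S)-4-methyl-5-oxooxolan-2-yl]propyl}octahydro-1H-pyrrolo[1,2-a]azepin-3-yl]oxolan-2-one | CC[C@H]([C@H]1CCCCN2[C@H]1CC[C@H]2[C@@H]1C[C@H](C)C(=O)O1)[C@H]1C[C@H](C)C(=O)O1 | target

**Count**
Total steps: 12. Longest linear sequence: 11 steps (steps 1 to 9, 11 and 12); step 10 is a one-step side branch.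

**Steps most likely to fail**

1. Step 11. The silyloxyfuran may add with poor threo/erythro discrimination at C18 or incomplete facial selectivity at C3, and the N,O-silyl acetal may collapse to the enamine before it is intercepted.
Fallback, which builds lactone A through a C3 aldehyde instead: it sets out from 21. The same iridium-catalysed hydrosilylation is followed by potassium vinyltrifluoroborate and BF3·OEt2, which creates only the C3 centre (anti to C9 as before) and should give the 3-vinyl amine F1. Ozonolysis of its trifluoroacetate salt (O3, CH2Cl2/MeOH, −78 °C; Me2S) should give the aldehyde F2. This is used at once in a Barbier reaction with ethyl 2-(bromomethyl)acrylate (Zn, aqueous NH4Cl/THF), where chelation of zinc between N4 and the aldehyde oxygen is expected to favour the threo hydroxy ester F3. Acid (TsOH) closes it to the α-methylene lactone F4, and hydrogenation (H2, Pd/C) from the face opposite C3 should give the cis methyl lactone, so the fallback rejoins the route at 26.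

2. Step 8. The ketimine may tautomerise to the enamine and scramble C9 before it is reduced, or hydride delivery may not be face-selective enough.
Fallback, which sets C9a by an auxiliary on an open chain and closes the azepane last: it sets out from 12. The Nef reaction of step 7 run on the chloride should give the chloro keto ester F5. Condensation with (S)-tert-butanesulfinamide (Ti(OEt)4, THF, 60 °C) should give the N-sulfinyl ketimine F6, and NaBH4 (THF, −48 °C) under control of the sulfinyl group should give the sulfinamide F7 with the 9aS configuration. HCl in MeOH removes the auxiliary and the free amine closes the γ-lactam to the N–H pyrrolidinone F8. NaH in DMF then closes the azepane by intramolecular N-alkylation with the primary chloride, and the fallback rejoins the route at 19.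

3. Step 4. Felkin control at C11 may be modest, and C10 may epimerise in the presence of TiCl4.
Fallback, which sets C11 by reagent control: it sets out from 7. Allylation with (+)-B-allyldiisopinocampheylborane (Et2O, −78 °C, ethanolamine work-up) should give the homoallylic alcohol F9 with the 11R configuration. Hydroboration with 9-BBN and oxidation with Me3NO should give the 1,4-diol F10, and TEMPO with PhI(OAc)2 oxidises the diol through the lactol to the lactone, where the fallback rejoins the route at 10.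

**Further compounds**
F1 | step 11 | (3S,5R)-5-{(1R)-1-[(3S,9R,9aS)-3-ethenyloctahydro-1H-pyrrolo[1,2-a]azepin-9-yl]propyl}-3-methyloxolan-2-one | CC[C@H]([C@H]1CCCCN2[C@H]1CC[C@H]2C=C)[C@H]1C[C@H](C)C(=O)O1
F2 | step 11 | (3S,9R,9aS)-9-{(1R)-1-[(2R,4S)-4-methyl-5-oxooxolan-2-yl]propyl}octahydro-1H-pyrrolo[1,2-a]azepine-3-carbaldehyde | CC[C@H]([C@H]1CCCCN2[C@H]1CC[C@H]2C=O)[C@H]1C[C@H](C)C(=O)O1
F3 | step 11 | ethyl (4S)-4-hydroxy-2-methylidene-4-[(3S,9R,9aS)-9-{(1R)-1-[(2R,4S)-4-methyl-5-oxooxolan-2-yl]propyl}octahydro-1H-pyrrolo[1,2-a]azepin-3-yl]butanoate | CC[C@H]([C@H]1CCCCN2[C@H]1CC[C@H]2[C@@H](O)CC(=C)C(=O)OCC)[C@H]1C[C@H](C)C(=O)O1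
F4 | step 11 | (5S)-3-methylidene-5-[(3S,9R,9aS)-9-{(1R)-1-[(2R,4S)-4-methyl-5-oxooxolan-2-yl]propyl}octahydro-1H-pyrrolo[1,2-a]azepin-3-yl]oxolan-2-one | CC[C@H]([C@H]1CCCCN2[C@H]1CC[C@H]2[C@@H]1CC(=C)C(=O)O1)[C@H]1C[C@H](C)C(=O)O1
F5 | step 8 | methyl (5R,6R)-5-(4-chlorobutyl)-4-oxo-6-[(2R)-5-oxooxolan-2-yl]octanoate | CC[C@H]([C@H](C(=O)CCC(=O)OC)CCCCCl)[C@H]1CCC(=O)O1
F6 | step 8 | methyl (5R,6R)-4-{[(S)-tert-butylsulfinyl]imino}-5-(4-chlorobutyl)-6-[(2R)-5-oxooxolan-2-yl]octanoate | CC[C@H]([C@H](C(CCC(=O)OC)=N[S@@](=O)C(C)(C)C)CCCCCl)[C@H]1CCC(=O)O1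
F7 | step 8 | methyl (4S,5R,6R)-4-{[(S)-tert-butylsulfinyl]amino}-5-(4-chlorobutyl)-6-[(2R)-5-oxooxolan-2-yl]octanoate | CC[C@H]([C@H]([C@H](CCC(=O)OC)N[S@@](=O)C(C)(C)C)CCCCCl)[C@H]1CCC(=O)O1
F8 | step 8 | (5S)-5-{(1R,2R)-1-(4-chlorobutyl)-2-[(2R)-5-oxooxolan-2-yl]butyl}pyrrolidin-2-one | CC[C@H]([C@H]([C@@H]1CCC(=O)N1)CCCCCl)[C@H]1CCC(=O)O1
F9 | step 4 | (4R,5R,6R)-10-chloro-5-ethyl-6-(nitromethyl)dec-1-en-4-ol | CC[C@H]([C@H](C[N+](=O)[O-])CCCCCl)[C@H](O)CC=C
F10 | step 4 | (4R,5R,6R)-10-chloro-5-ethyl-6-(nitromethyl)decane-1,4-diol | CC[C@H]([C@H](C[N+](=O)[O-])CCCCCl)[C@H](O)CCCO
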